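## The problem

Target 33 is a diaryl ether of two oxygenated benzene rings, each carrying one C15 arm, a 3,7,11-trimethyldodeca-1,6,10-trien-3-yl group bound through its C3. Ring A is a 2-aryloxyphenol with the arm para to the free hydroxyl; ring B is a catechol whose third, ether oxygen lies next to the diol, with the arm para to the central oxygen. No ring besides the two arenes has to be made, so the work lies in building two chains with 6E geometry and in forming one aryl–O–aryl bond between two carbons that each have an oxygen neighbour. The only stereocentres are the two C3 atoms, all-carbon quaternary and benzylic, each bearing aryl, methyl, vinyl (C1=C2) and the homogeranyl chain (C4 onward). They are separated by the whole diaryl ether and cannot control each other, and they have opposite descriptors (3R on ring A, 3S on ring B) although their substituents are of the same kind, so each must be set by a reagent, and the two by mirror-image reagents. The six alkenes exclude hydrogenolysis, free halogen and strong acid (C6=C7 and C10=C11 hydrate or cyclise through tertiary cations), and the ring B catechol oxidises easily once free, so the phenols must stay masked to the end and be released gently. The feature that opens a short asymmetric entry is the local symmetry at C3: the vinyl group C1=C2 and the chain atoms C4–C5 are both two-carbon arms, so C3 is the central carbon of an achiral aryl(methyl)divinylmethane in which one of two enantiotopic vinyl groups has been saturated and extended. C5 is then bound to the sp2 carbon C6, a bond that a cross-coupling can form with the alkene geometry already fixed.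

## Retrosynthesis

**33 from 32.** Only the three O–CH2OMe bonds are cut. The MOM ether was chosen for all three phenols because it survives bases, hydride, organolithium, palladium and copper chemistry, directs ortho-lithiation on ring B, and leaves by mild acid methanolysis. The forward step must cleave three aryl acetals without touching the trisubstituted alkenes.

**32 from 20 and 31.** The ring B C–O bond of the diaryl ether is cut, giving the ring A phenol 20 and the ring B iodide 31. Cutting here, after both stereocentres exist, is preferred to an earlier ether formation: a diaryl ether carrying both prochiral carbons would ask one catalyst for opposite senses at two nearly identical sites. Ring B is the electrophile because its ether carbon lies ortho to a MOM ether and can be metalated on the finished arm. Ring A is the nucleophile because its two oxygens can be differentiated from the start. The forward reaction is a copper-catalysed coupling of two ortho-alkoxy partners.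

**31 from 29.** The C–I bond is cut back to the aryllithium 30 made by directed ortho-lithiation. Of the two positions ortho to a MOM ether in 29, one is flanked by the quaternary carbon and is shielded, so only the required one should react. Ring B therefore needs only two oxygens and no halogen that would have to survive two palladium steps and a hydride catalyst.

**20 from 13 and 18; 29 from 28 and 18.** The C5–C6 bond is cut. An sp3–sp2 Suzuki coupling joins the primary boronate to the E alkenyl iodide 18 with retention, so the 6E geometry is bought in, not made by an olefination that would give E/Z mixtures at a trisubstituted alkene. On ring A the silyl ether 19 is cleaved in the same operation to release the phenol 20.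

**18 from 16, and 16 from 14.** The C–I and C–CH3 bonds of 18 come from syn methylalumination of the terminal alkyne 16 (alkenylalane 17) and iodinolysis. Alkyne 16 comes from the methyl ketone 14 through its kinetic enol phosphate 15.

**13 from 11 and 12; 28 from 27 and 12 (key disconnection).** The C5–B and C4–H bonds are cut, and with them the stereocentre disappears: 11 and 27 are achiral. Both arms then come from the same kind of achiral sequence, and only the ligand enantiomer decides 3R or 3S. The forward reaction must choose one of two enantiotopic vinyl groups, place boron on the terminal carbon and stop after one addition of pinacolborane 12.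

**11 from 9, 8, 5 and 6; 27 from 25, 24, 22 and 6.** The two C=C bonds are cut to the malondialdehydes 10 and 26, which are generated from the diols 9 and 25 and methylenated without isolation. The diols come from the malonates 8 and 24 by hydride reduction. The aryl–C3 bond is cut to the aryl bromides 5 and 22 and diethyl malonate 6. The parent malonate is used, not a methyl-substituted one, because α-substituted malonate enolates are poor partners in palladium-catalysed arylation. The coupling products 7 and 23 are formed as enolates and are C-methylated in the same flask.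

**5 from 1; 22 from 21.** Bromide 5 has bromine para to the MOM ether and meta to the silyl ether. This pattern comes from 1 by MOM protection, exchange of the formyl carbon for oxygen by Baeyer–Villiger oxidation (formate 3, phenol 4) and silylation. Bromide 22 is the bis-MOM ether of 21.

## Roads not taken

**Alternative 1:** Both C3–C4 bonds would be cut at once. The diaryl ether bis-carbamate A2, with carbinol carbons of opposite configuration on the two rings, would be lithiated at both benzylic positions with an alkyllithium base and trapped with homogeranyl pinacol boronate A3. A 1,2-migration assisted by a Lewis acid/methanol additive would give the bis(tertiary boronic ester) A1, and a two-fold Zweifel olefination would then turn each C–B bond into the vinyl group.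
- Merits: the reaction class is well established for secondary benzylic carbamates and transfers configuration to the quaternary carbon stereospecifically. Both chains are attached in one flask to a preformed diaryl ether, so no late ether coupling is needed.
- Weak points: A2 needs two carbinol centres of opposite sense on one molecule, which brings back the need for two separately controlled asymmetric steps. The alkyllithium base meets three MOM ethers that direct ring lithiation in competition with benzylic deprotonation. Any shortfall at either centre gives diastereomers with remote stereocentres that would be hard to separate. The Zweifel step uses iodine in the presence of four trisubstituted alkenes and two hindered tertiary boronates.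
- Comparison: this road has the better precedent for the quaternary centre and needs no new catalytic reaction. The chosen plan sets against it an achiral precursor, one achiral sequence serving both arms, and no strong base or free iodine once the polyene is present.

**Alternative 2:** The C3–C2 bond to the vinyl group would be cut. The α-homogeranylstyrene A5 and ethene A6 would react under a cationic nickel hydride catalyst bearing a chiral phosphoramidite. Hydrogen would go to the =CH2 carbon (the future C3 methyl) and the vinyl group to C3, giving the (S)-configured ring B bromide A4 with the complete arm.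
- Merits: asymmetric hydrovinylation of α-alkylstyrenes is a known route to all-carbon quaternary centres. The chain is complete before the key step, so no sp3–sp2 coupling follows. A6 is the cheapest possible reagent, and the bromide of A4 is ready for the ether coupling.
- Weak points: the cationic nickel hydride is also an alkene isomerisation catalyst, and A5 offers it two trisubstituted alkenes. Two adjacent MOM ethers can chelate the Lewis-acidic metal. The catalyst must tell the nascent methyl from a CH2CH2R chain. A5 itself needs a regiodefined 1,1-disubstituted alkene synthesis.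
- Comparison: per arm this road is about two steps shorter and rests on precedent. The chosen plan sets against it a stereo-determining step run on a substrate whose only alkenes are the two that are meant to compete, a neutral hydride catalyst that tolerates ethers, and a larger steric contrast (aryl against methyl) at the carbon being read.

**Alternative 3:** The aryl–C3 bond of ring A would be cut at the last stage. The ring A pinacol boronate A8 of the otherwise complete diaryl ether would couple SN2' with (2E,6E)-farnesyl diethyl phosphate A9 under a copper alkoxide carrying a chiral N-heterocyclic carbene, giving the tris-MOM ether A7, which is identical with 32.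
- Merits: it is the most convergent road. The natural C15 unit is used intact with both E alkenes, the reaction type is known for aryl boronates and trisubstituted allylic phosphates, and it ends one step before the target.
- Weak points: the step sets only the ring A centre, so the ring B arm in A8 must have been made earlier by the same reaction with the mirror-image ligand, followed by boron and halogen bookkeeping on one diaryl ether. The catalyst must distinguish the two γ-substituents of A9, methyl and a CH2 chain, which is a small steric difference. The linear α-product would be a close isomer, and stereoisomers from imperfect selectivity at the late stage could not be removed.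
- Comparison: this road is clearly shorter than the chosen plan, since it needs neither the C5–C6 coupling nor an alkenyl iodide, and the same bond construction is kept in reserve as the fallback for steps 7 and 15. The chosen plan sets against it a catalyst that reads aryl against methyl, and a second hydroboration that should remove the minor enantiomer.

Key step: step 7

Assumption: the sense of induction of the cobalt catalyst on this substrate class is not known; the ligand enantiomer that delivers 3R on ring A in step 7 is assigned by a test reaction, and its mirror image is taken to deliver 3S in step 15.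

In the conditions, L is N-(2,6-diisopropylphenyl)-1-[6-(4-isopropyl-4,5-dihydro-1,3-oxazol-2-yl)pyridin-2-yl]ethan-1-imine, used as its CoCl2 complex.

## Route

Step 1
Reactants: 1 5-bromo-2-hydroxybenzaldehyde
Product: 2 5-bromo-2-(methoxymethoxy)benzaldehyde
Conditions: MeOCH2Cl, i-Pr2NEt, CH2Cl2, 0 °C → rt
Reagents that add atoms: chloromethyl methyl ether, COCCl
Why: O-alkylation of the phenoxide (Williamson-type acetal formation); the amine base leaves the aldehyde and the bromide untouched.

Step 2
Reactants: 2 5-bromo-2-(methoxymethoxy)benzaldehyde
Product: 4 5-bromo-2-(methoxymethoxy)phenol, via aryl formate 3 (not isolated)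
Conditions: mCPBA, CH2Cl2, rt; then K2CO3 (cat.), MeOH, rt
Reagents that add atoms: 3-chloroperoxybenzoic acid, O=C(OO)c1cccc(Cl)c1
Why: Baeyer–Villiger (Dakin-type) oxidation; the aryl group ortho to the alkoxy substituent migrates in preference to hydride, and mild methanolysis of the formate frees the phenol without touching the MOM ether.

Step 3
Reactants: 4 5-bromo-2-(methoxymethoxy)phenol
Product: 5 [5-bromo-2-(methoxymethoxy)phenoxy]triisopropylsilane
Conditions: i-Pr3SiCl, imidazole, DMF, rt
Reagents that add atoms: triisopropylsilyl chloride, CC(C)[Si](Cl)(C(C)C)C(C)C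
Why: Silylation of the phenol; the bulky triisopropylsilyl group is chosen to survive the malonate enolate, hydride reduction and the ylide, and is orthogonal to MOM.

Step 4
Reactants: 5 [5-bromo-2-(methoxymethoxy)phenoxy]triisopropylsilane; 6 diethyl malonate
Product: 8 diethyl 2-methyl-2-[4-(methoxymethoxy)-3-(triisopropylsilyloxy)phenyl]malonate, via arylmalonate 7 (not isolated)
Conditions: Pd(dba)2, P(t-Bu)3, NaH (2.2 equiv), THF, 70 °C; then MeI, rt
Reagents that add atoms: iodomethane, CI
Why: Palladium-catalysed α-arylation of a malonate enolate, followed by malonic ester C-alkylation in the same flask; the coupling product is more acidic than 6 and is present as its sodium enolate, so it is methylated directly.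

Step 5
Reactants: 8 diethyl 2-methyl-2-[4-(methoxymethoxy)-3-(triisopropylsilyloxy)phenyl]malonate
Product: 9 2-methyl-2-[4-(methoxymethoxy)-3-(triisopropylsilyloxy)phenyl]propane-1,3-diol
Conditions: LiAlH4, THF, 0 °C; H2O/NaOH work-up
Reagents that add atoms: none
Why: Hydride reduction of both esters; the quaternary α-carbon has no hydrogen, so neither elimination nor epimerisation can interfere, and the hindered aryl silyl ether should hold at 0 °C.

Step 6
Reactants: 9 2-methyl-2-[4-(methoxymethoxy)-3-(triisopropylsilyloxy)phenyl]propane-1,3-diol
Product: 11 triisopropyl[2-(methoxymethoxy)-5-(3-methylpenta-1,4-dien-3-yl)phenoxy]silane, via dialdehyde 10 (not isolated)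
Conditions: (COCl)2, DMSO, CH2Cl2, −78 °C; Et3N; then Ph3P=CH2 (excess, from Ph3PCH3Br and KN(SiMe3)2, THF), −78 °C → rt
Reagents that add atoms: methyltriphenylphosphonium bromide, C[P+](c1ccccc1)(c1ccccc1)c1ccccc1.[Br-]
Why: Double Swern oxidation and double Wittig methylenation in one flask; the non-enolisable but deformylation-prone malondialdehyde 10 is never isolated and meets excess ylide at low temperature.

Step 7
Reactants: 11 triisopropyl[2-(methoxymethoxy)-5-(3-methylpenta-1,4-dien-3-yl)phenoxy]silane; 12 pinacolborane
Product: 13 triisopropyl{2-(methoxymethoxy)-5-[(3R)-3-methyl-5-(4,4,5,5-tetramethyl-1,3,2-dioxaborolan-2-yl)pent-1-en-3-yl]phenoxy}silane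
Conditions: CoCl2·L (3 mol%, the ligand enantiomer that gives the 3R boronate), NaBHEt3 (6 mol%), 12 (1.05 equiv), THF, 0 °C → rt
Reagents that add atoms: none
Why: Proposed new method: NaBHEt3 reduces the CoCl2–ligand complex to a low-valent cobalt hydride; one vinyl group of 11 binds and inserts into Co–H with cobalt on the terminal carbon (C4–H formed), and σ-bond metathesis of the primary alkylcobalt with 12 forms the C5–B bond and returns the hydride. The closest known reaction type is the anti-Markovnikov asymmetric hydroboration of 1,1-disubstituted aryl alkenes and the desymmetrising hydrosilylation or hydroboration of prochiral dienes with this family of chiral cobalt hydride catalysts; an acyclic aryl(methyl)divinylmethane has not been used. No ring closes. C3 becomes stereogenic through the choice between its two enantiotopic vinyl groups, and the ligand controls that choice: with the alkene bound, the allylic C3 holds aryl and methyl in fixed positions, and the oxazoline substituent and the N-aryl wall of the pincer should accept only one arrangement. The step needs group selection, terminal boron and mono-addition. The quaternary C3 beside the alkene enforces insertion with cobalt on CH2 and excludes alkene isomerisation, since C3 carries no hydrogen, and one equivalent of 12 limits double addition. Any second hydroboration should fall mainly on the minor enantiomer of 13, whose remaining vinyl group is the one the catalyst prefers, so the enantiomeric purity of 13 should rise with conversion. The aryl silyl ether and the MOM acetal are inert to the neutral hydride catalyst.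

Step 8
Reactants: 14 6-methylhept-5-en-2-one
Product: 16 6-methylhept-5-en-1-yne, via enol phosphate 15 (not isolated)
Conditions: LiN(i-Pr)2, THF, −78 °C; ClP(O)(OEt)2; then LiN(i-Pr)2 (2.3 equiv), −78 °C → rt
Reagents that add atoms: none
Why: Methyl ketone to terminal alkyne by kinetic deprotonation on the methyl side, O-phosphorylation and base-induced elimination of the enol phosphate; the trisubstituted alkene is inert to the amide base.

Step 9
Reactants: 16 6-methylhept-5-en-1-yne
Product: 18 (1E)-1-iodo-2,6-dimethylhepta-1,5-diene, via alkenylalane 17 (not isolated)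
Conditions: Me3Al, Cp2ZrCl2, CH2Cl2, 0 °C → rt; then I2, THF, −30 °C
Reagents that add atoms: trimethylaluminium, C[Al](C)C; iodine, II
Why: Zirconium-catalysed methylalumination of the alkyne (Negishi carboalumination) is a syn addition with aluminium at the terminal carbon, and iodinolysis replaces aluminium with retention, which fixes the E geometry.

Step 10
Reactants: 13 triisopropyl{2-(methoxymethoxy)-5-[(3R)-3-methyl-5-(4,4,5,5-tetramethyl-1,3,2-dioxaborolan-2-yl)pent-1-en-3-yl]phenoxy}silane; 18 (1E)-1-iodo-2,6-dimethylhepta-1,5-diene
Product: 20 2-(methoxymethoxy)-5-[(3R,6E)-3,7,11-trimethyldodeca-1,6,10-trien-3-yl]phenol, via silyl ether 19 (not isolated)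
Conditions: Pd(OAc)2, RuPhos, KOH, THF/H2O, 70 °C; then n-Bu4NF, THF, rt; aq. NH4Cl
Reagents that add atoms: none
Why: B-alkyl Suzuki–Miyaura coupling of a hydroxide-activated primary pinacol boronate with an alkenyl iodide, with retention of the E geometry; fluoride then cleaves the aryl silyl ether. C3 has no hydrogen and no leaving group, so its configuration cannot change.

Step 11
Reactants: 21 4-bromobenzene-1,2-diol
Product: 22 4-bromo-1,2-bis(methoxymethoxy)benzene
Conditions: MeOCH2Cl, i-Pr2NEt, CH2Cl2, 0 °C → rt
Reagents that add atoms: chloromethyl methyl ether, COCCl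
Why: Double O-alkylation of the catechol to the bis-acetal, which protects both phenols and later directs ring lithiation.

Step 12
Reactants: 22 4-bromo-1,2-bis(methoxymethoxy)benzene; 6 diethyl malonate
Product: 24 diethyl 2-[3,4-bis(methoxymethoxy)phenyl]-2-methylmalonate, via arylmalonate 23 (not isolated)
Conditions: Pd(dba)2, P(t-Bu)3, NaH (2.2 equiv), THF, 70 °C; then MeI, rt
Reagents that add atoms: iodomethane, CI
Why: Palladium-catalysed malonate α-arylation followed by C-methylation of the enolate in the same flask, as in step 4.

Step 13
Reactants: 24 diethyl 2-[3,4-bis(methoxymethoxy)phenyl]-2-methylmalonate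
Product: 25 2-[3,4-bis(methoxymethoxy)phenyl]-2-methylpropane-1,3-diol
Conditions: LiAlH4, THF, 0 °C; H2O/NaOH work-up
Reagents that add atoms: none
Why: Hydride reduction of both esters; MOM ethers are inert to LiAlH4.

Step 14
Reactants: 25 2-[3,4-bis(methoxymethoxy)phenyl]-2-methylpropane-1,3-diol
Product: 27 1,2-bis(methoxymethoxy)-4-(3-methylpenta-1,4-dien-3-yl)benzene, via dialdehyde 26 (not isolated)
Conditions: (COCl)2, DMSO, CH2Cl2, −78 °C; Et3N; then Ph3P=CH2 (excess, from Ph3PCH3Br and KN(SiMe3)2, THF), −78 °C → rt
Reagents that add atoms: methyltriphenylphosphonium bromide, C[P+](c1ccccc1)(c1ccccc1)c1ccccc1.[Br-]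
Why: One-flask double Swern oxidation and double Wittig methylenation, as in step 6.

Step 15
Reactants: 27 1,2-bis(methoxymethoxy)-4-(3-methylpenta-1,4-dien-3-yl)benzene; 12 pinacolborane
Product: 28 2-{(3S)-3-[3,4-bis(methoxymethoxy)phenyl]-3-methylpent-4-en-1-yl}-4,4,5,5-tetramethyl-1,3,2-dioxaborolane
Conditions: CoCl2·L (3 mol%, the ligand enantiomer that gives the 3S boronate), NaBHEt3 (6 mol%), 12 (1.05 equiv), THF, 0 °C → rt
Reagents that add atoms: none
Why: Proposed new method: the same cobalt hydride cycle as in step 7 (alkene insertion with cobalt on the terminal carbon, then σ-bond metathesis with 12), run with the mirror-image ligand so that the other enantiotopic vinyl group reacts and C3 becomes S; the closest known reaction type is again the cobalt-catalysed asymmetric hydroboration of aryl alkenes and the desymmetrisation of prochiral dienes, and the ring substituents that differ from 11 are remote from the reacting alkenes.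

Step 16
Reactants: 28 2-{(3S)-3-[3,4-bis(methoxymethoxy)phenyl]-3-methylpent-4-en-1-yl}-4,4,5,5-tetramethyl-1,3,2-dioxaborolane; 18 (1E)-1-iodo-2,6-dimethylhepta-1,5-diene
Product: 29 1,2-bis(methoxymethoxy)-4-[(3S,6E)-3,7,11-trimethyldodeca-1,6,10-trien-3-yl]benzene
Conditions: Pd(OAc)2, RuPhos, KOH, THF/H2O, 70 °C
Reagents that add atoms: none
Why: B-alkyl Suzuki–Miyaura coupling with retention of the alkenyl iodide geometry, as in step 10.

Step 17
Reactants: 29 1,2-bis(methoxymethoxy)-4-[(3S,6E)-3,7,11-trimethyldodeca-1,6,10-trien-3-yl]benzene
Product: 31 1-iodo-2,3-bis(methoxymethoxy)-5-[(3S,6E)-3,7,11-trimethyldodeca-1,6,10-trien-3-yl]benzene, via aryllithium 30 (not isolated)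
Conditions: n-BuLi, THF, 0 °C; then ICH2CH2I, −78 °C → rt
Reagents that add atoms: 1,2-diiodoethane, ICCI
Why: Directed ortho-metalation by the MOM ether; the other position ortho to an acetal is wedged against the quaternary carbon, so lithiation should occur next to the MOM ether para to the arm. 1,2-Diiodoethane delivers iodine to the aryllithium without exposing the alkenes to free iodine.

Step 18
Reactants: 20 2-(methoxymethoxy)-5-[(3R,6E)-3,7,11-trimethyldodeca-1,6,10-trien-3-yl]phenol; 31 1-iodo-2,3-bis(methoxymethoxy)-5-[(3S,6E)-3,7,11-trimethyldodeca-1,6,10-trien-3-yl]benzene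
Product: 32 1,2-bis(methoxymethoxy)-3-{2-(methoxymethoxy)-5-[(3R,6E)-3,7,11-trimethyldodeca-1,6,10-trien-3-yl]phenoxy}-5-[(3S,6E)-3,7,11-trimethyldodeca-1,6,10-trien-3-yl]benzene
Conditions: CuI, N,N-dimethylglycine·HCl, Cs2CO3, 1,4-dioxane, 100 °C
Reagents that add atoms: none
Why: Ullmann diaryl ether synthesis with an amino acid ligand, which allows coupling of ortho-substituted, electron-rich partners below the temperature at which the alkenes would suffer; the base-stable MOM ethers and both quaternary centres are unaffected.

Step 19
Reactants: 32 1,2-bis(methoxymethoxy)-3-{2-(methoxymethoxy)-5-[(3R,6E)-3,7,11-trimethyldodeca-1,6,10-trien-3-yl]phenoxy}-5-[(3S,6E)-3,7,11-trimethyldodeca-1,6,10-trien-3-yl]benzene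
Product: 33 3-{2-hydroxy-5-[(3R,6E)-3,7,11-trimethyldodeca-1,6,10-trien-3-yl]phenoxy}-5-[(3S,6E)-3,7,11-trimethyldodeca-1,6,10-trien-3-yl]benzene-1,2-diol
Conditions: dilute HCl, MeOH/THF, rt → 40 °C, degassed
Reagents that add atoms: none
Why: Acid-catalysed acetal exchange with methanol removes the three aryl MOM groups as dimethoxymethane; dilute acid and excess methanol keep the trisubstituted alkenes intact, and exclusion of air protects the freed catechol.

## Compound list

1 | 5-bromo-2-hydroxybenzaldehyde | O=Cc1cc(Br)ccc1O | starting material
2 | 5-bromo-2-(methoxymethoxy)benzaldehyde | COCOc1ccc(Br)cc1C=O | intermediate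
3 | 5-bromo-2-(methoxymethoxy)phenyl formate (not isolated) | COCOc1ccc(Br)cc1OC=O | intermediate
4 | 5-bromo-2-(methoxymethoxy)phenol | COCOc1ccc(Br)cc1O | intermediate
5 | [5-bromo-2-(methoxymethoxy)phenoxy]triisopropylsilane | COCOc1ccc(Br)cc1O[Si](C(C)C)(C(C)C)C(C)C | intermediate
6 | diethyl malonate | CCOC(=O)CC(=O)OCC | starting material
7 | diethyl 2-[4-(methoxymethoxy)-3-(triisopropylsilyloxy)phenyl]malonate (as sodium enolate, not isolated) | CCOC(=O)C(C(=O)OCC)c1ccc(OCOC)c(O[Si](C(C)C)(C(C)C)C(C)C)c1 | intermediate
8 | diethyl 2-methyl-2-[4-(methoxymethoxy)-3-(triisopropylsilyloxy)phenyl]malonate | CCOC(=O)C(C)(C(=O)OCC)c1ccc(OCOC)c(O[Si](C(C)C)(C(C)C)C(C)C)c1 | intermediate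
9 | 2-methyl-2-[4-(methoxymethoxy)-3-(triisopropylsilyloxy)phenyl]propane-1,3-diol | OCC(C)(CO)c1ccc(OCOC)c(O[Si](C(C)C)(C(C)C)C(C)C)c1 | intermediate
10 | 2-methyl-2-[4-(methoxymethoxy)-3-(triisopropylsilyloxy)phenyl]propanedial (not isolated) | O=CC(C)(C=O)c1ccc(OCOC)c(O[Si](C(C)C)(C(C)C)C(C)C)c1 | intermediate
11 | triisopropyl[2-(methoxymethoxy)-5-(3-methylpenta-1,4-dien-3-yl)phenoxy]silane | C=CC(C)(C=C)c1ccc(OCOC)c(O[Si](C(C)C)(C(C)C)C(C)C)c1 | intermediate
12 | pinacolborane (4,4,5,5-tetramethyl-1,3,2-dioxaborolane) | [H]B1OC(C)(C)C(C)(C)O1 | starting material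
13 | triisopropyl{2-(methoxymethoxy)-5-[(3R)-3-methyl-5-(4,4,5,5-tetramethyl-1,3,2-dioxaborolan-2-yl)pent-1-en-3-yl]phenoxy}silane | C=C[C@@](C)(CCB1OC(C)(C)C(C)(C)O1)c1ccc(OCOC)c(O[Si](C(C)C)(C(C)C)C(C)C)c1 | intermediate
14 | 6-methylhept-5-en-2-one | CC(=O)CCC=C(C)C | starting material
15 | diethyl 6-methylhepta-1,5-dien-2-yl phosphate (not isolated) | C=C(CCC=C(C)C)OP(=O)(OCC)OCC | intermediate
16 | 6-methylhept-5-en-1-yne | C#CCCC=C(C)C | intermediate
17 | [(1E)-2,6-dimethylhepta-1,5-dien-1-yl]dimethylalane (not isolated) | C[Al](C)/C=C(\C)CCC=C(C)C | intermediate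
18 | (1E)-1-iodo-2,6-dimethylhepta-1,5-diene | I/C=C(\C)CCC=C(C)C | intermediate
19 | triisopropyl{2-(methoxymethoxy)-5-[(3R,6E)-3,7,11-trimethyldodeca-1,6,10-trien-3-yl]phenoxy}silane (not isolated) | C=C[C@@](C)(CC/C=C(\C)CCC=C(C)C)c1ccc(OCOC)c(O[Si](C(C)C)(C(C)C)C(C)C)c1 | intermediate
20 | 2-(methoxymethoxy)-5-[(3R,6E)-3,7,11-trimethyldodeca-1,6,10-trien-3-yl]phenol | C=C[C@@](C)(CC/C=C(\C)CCC=C(C)C)c1ccc(OCOC)c(O)c1 | intermediate
21 | 4-bromobenzene-1,2-diol (4-bromocatechol) | Oc1ccc(Br)cc1O | starting material
22 | 4-bromo-1,2-bis(methoxymethoxy)benzene | COCOc1ccc(Br)cc1OCOC | intermediate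
23 | diethyl 2-[3,4-bis(methoxymethoxy)phenyl]malonate (as sodium enolate, not isolated) | CCOC(=O)C(C(=O)OCC)c1ccc(OCOC)c(OCOC)c1 | intermediate
24 | diethyl 2-[3,4-bis(methoxymethoxy)phenyl]-2-methylmalonate | CCOC(=O)C(C)(C(=O)OCC)c1ccc(OCOC)c(OCOC)c1 | intermediate
25 | 2-[3,4-bis(methoxymethoxy)phenyl]-2-methylpropane-1,3-diol | OCC(C)(CO)c1ccc(OCOC)c(OCOC)c1 | intermediate
26 | 2-[3,4-bis(methoxymethoxy)phenyl]-2-methylpropanedial (not isolated) | O=CC(C)(C=O)c1ccc(OCOC)c(OCOC)c1 | intermediate
27 | 1,2-bis(methoxymethoxy)-4-(3-methylpenta-1,4-dien-3-yl)benzene | C=CC(C)(C=C)c1ccc(OCOC)c(OCOC)c1 | intermediate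
28 | 2-{(3S)-3-[3,4-bis(methoxymethoxy)phenyl]-3-methylpent-4-en-1-yl}-4,4,5,5-tetramethyl-1,3,2-dioxaborolane | C=C[C@](C)(CCB1OC(C)(C)C(C)(C)O1)c1ccc(OCOC)c(OCOC)c1 | intermediate
29 | 1,2-bis(methoxymethoxy)-4-[(3S,6E)-3,7,11-trimethyldodeca-1,6,10-trien-3-yl]benzene | C=C[C@](C)(CC/C=C(\C)CCC=C(C)C)c1ccc(OCOC)c(OCOC)c1 | intermediate
30 | {2,3-bis(methoxymethoxy)-5-[(3S,6E)-3,7,11-trimethyldodeca-1,6,10-trien-3-yl]phenyl}lithium (not isolated) | C=C[C@](C)(CC/C=C(\C)CCC=C(C)C)c1cc([Li])c(OCOC)c(OCOC)c1 | intermediate
31 | 1-iodo-2,3-bis(methoxymethoxy)-5-[(3S,6E)-3,7,11-trimethyldodeca-1,6,10-trien-3-yl]benzene | C=C[C@](C)(CC/C=C(\C)CCC=C(C)C)c1cc(I)c(OCOC)c(OCOC)c1 | intermediate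
32 | 1,2-bis(methoxymethoxy)-3-{2-(methoxymethoxy)-5-[(3R,6E)-3,7,11-trimethyldodeca-1,6,10-trien-3-yl]phenoxy}-5-[(3S,6E)-3,7,11-trimethyldodeca-1,6,10-trien-3-yl]benzene | C=C[C@@](C)(CC/C=C(\C)CCC=C(C)C)c1ccc(OCOC)c(Oc2cc([C@](C)(C=C)CC/C=C(\C)CCC=C(C)C)cc(OCOC)c2OCOC)c1 | intermediate
33 | 3-{2-hydroxy-5-[(3R,6E)-3,7,11-trimethyldodeca-1,6,10-trien-3-yl]phenoxy}-5-[(3S,6E)-3,7,11-trimethyldodeca-1,6,10-trien-3-yl]benzene-1,2-diol | C=C[C@@](C)(CC/C=C(\C)CCC=C(C)C)c1ccc(O)c(Oc2cc([C@](C)(C=C)CC/C=C(\C)CCC=C(C)C)cc(O)c2O)c1 | target

## Step count and least certain steps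

Total step count: 19. Longest linear sequence: 10 steps (steps 1–7, 10, 18 and 19). The ring B branch (steps 11–17) and the alkenyl iodide branch (steps 8 and 9) are shorter.

**Step 7 (key step, new method).** The most likely failure is insufficient discrimination between the two enantiotopic vinyl groups, because the catalyst has to read aryl against methyl on a carbon that is not part of the alkene it binds. Over-addition to a bis-boronate and slow insertion at a vinyl group beside a quaternary carbon would lower the yield further. The fallback uses known chemistry and makes the aryl–C3 bond and the vinyl group together by copper-catalysed enantioselective SN2' arylation of a trisubstituted allylic phosphate. Bromide 5 is converted by Miyaura borylation (bis(neopentyl glycolato)diboron, Pd(dppf)Cl2, KOAc, dioxane) into 2-[4-(methoxymethoxy)-3-(triisopropylsilyloxy)phenyl]-5,5-dimethyl-1,3,2-dioxaborinane F1. This is coupled with (2E,6E)-farnesyl diethyl phosphate F2, made from commercial (2E,6E)-farnesol and ClP(O)(OEt)2, under CuCl, a chiral hydroxy-substituted N-heterocyclic carbene and NaOMe in THF. Attack at the methyl-bearing γ-carbon gives silyl ether 19, which is desilylated as in the second operation of step 10. The detour sets out from 5 and comes back to the route at 19.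

**Step 15 (new method).** The same hazards apply on ring B: poor group selection by the mirror-image catalyst, and over-addition. The fallback is the same known SN2' arylation. Bromide 22 is borylated as above to 2-[3,4-bis(methoxymethoxy)phenyl]-5,5-dimethyl-1,3,2-dioxaborinane F3, which is coupled with F2 under CuCl, the enantiomeric carbene and NaOMe to give 29. The detour sets out from 22 and comes back at 29.

**Step 6.** The likely failure is loss of a formyl group from the 1,3-dialdehyde by nucleophilic attack (retro-Claisen-type deformylation, or retro-aldol cleavage of the first Wittig adduct) before both carbonyls are methylenated. The same hazard exists in step 14. The fallback makes the two vinyl groups one after the other, so that no 1,3-dialdehyde ever exists.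
- Diol 9 is monosilylated (NaH, t-BuMe2SiCl, THF) to racemic 3-[tert-butyl(dimethyl)silyloxy]-2-methyl-2-[4-(methoxymethoxy)-3-(triisopropylsilyloxy)phenyl]propan-1-ol F4.
- Dess–Martin oxidation gives the aldehyde F5.
- Wittig methylenation gives the alkene F6.
- Camphorsulfonic acid in MeOH at 0 °C removes the alkyl silyl group, leaving the aryl silyl ether and the MOM ether, to give 2-methyl-2-[4-(methoxymethoxy)-3-(triisopropylsilyloxy)phenyl]but-3-en-1-ol F7.
- A second Dess–Martin oxidation gives 2-methyl-2-[4-(methoxymethoxy)-3-(triisopropylsilyloxy)phenyl]but-3-enal F8, and a second methylenation gives 11.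

The detour sets out from 9 and comes back at 11.

**Step 10.** The likely failure is slow transfer of the primary alkyl group from the pinacol boronate to palladium, which leaves time for β-hydride elimination of the alkylpalladium, protodeboronation, or Heck-type insertion of the vinyl group. Step 16 is the same reaction. The fallback changes the nucleophile to an organozinc and the coupling to a Negishi reaction.
- Boronate 13 is oxidised (NaBO3·4H2O, THF/H2O) to (3R)-3-methyl-3-[4-(methoxymethoxy)-3-(triisopropylsilyloxy)phenyl]pent-4-en-1-ol F9.
- I2, PPh3 and imidazole convert F9 into the primary iodide F10.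
- Zinc insertion (Zn, LiCl, THF, 40 °C) gives the alkylzinc iodide F11.
- Coupling of F11 with 18 (Pd(PPh3)4, THF, rt) gives 19.

The detour sets out from 13 and comes back at 19.

**Step 18.** The likely failure is sluggish C–O bond formation between two partners that each carry an ortho acetal, with reduction of the C–I bond competing at the temperature needed. The fallback is a Chan–Lam coupling at room temperature. Aryllithium 30, generated from 29 as in step 17, is quenched with B(OMe)3 and hydrolysed to {2,3-bis(methoxymethoxy)-5-[(3S,6E)-3,7,11-trimethyldodeca-1,6,10-trien-3-yl]phenyl}boronic acid F12. F12 is coupled with phenol 20 (Cu(OAc)2, pyridine, 4 Å molecular sieves, CH2Cl2, air) to give 32. The detour sets out from 29 and comes back at 32.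

**Step 19.** The likely failures are acid-induced hydration or cyclisation of the trisubstituted alkenes, alkylation of the electron-rich rings by methoxymethyl cation during the cleavage of three aryl acetals, and air oxidation of the freed catechol. The fallback avoids protic acid. Compound 32 is treated with Et3SiOTf and 2,2'-bipyridyl (CH2Cl2, 0 °C), which exchanges each aryl MOM group for a silyl group and gives the tris(triethylsilyl) ether F13. Buffered fluoride (n-Bu4NF, AcOH, THF, 0 °C) then releases 33. The detour sets out from 32 and comes back at 33.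

## Further compounds

F1 | step 7 | 2-[4-(methoxymethoxy)-3-(triisopropylsilyloxy)phenyl]-5,5-dimethyl-1,3,2-dioxaborinane | COCOc1ccc(B2OCC(C)(C)CO2)cc1O[Si](C(C)C)(C(C)C)C(C)C
F2 | step 7 | (2E,6E)-farnesyl diethyl phosphate | CCOP(=O)(OCC)OC/C=C(\C)CC/C=C(\C)CCC=C(C)C
F3 | step 15 | 2-[3,4-bis(methoxymethoxy)phenyl]-5,5-dimethyl-1,3,2-dioxaborinane | COCOc1ccc(B2OCC(C)(C)CO2)cc1OCOC
F4 | step 6 | racemic 3-[tert-butyl(dimethyl)silyloxy]-2-methyl-2-[4-(methoxymethoxy)-3-(triisopropylsilyloxy)phenyl]propan-1-ol | CC(CO)(CO[Si](C)(C)C(C)(C)C)c1ccc(OCOC)c(O[Si](C(C)C)(C(C)C)C(C)C)c1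
F5 | step 6 | racemic 3-[tert-butyl(dimethyl)silyloxy]-2-methyl-2-[4-(methoxymethoxy)-3-(triisopropylsilyloxy)phenyl]propanal | CC(C=O)(CO[Si](C)(C)C(C)(C)C)c1ccc(OCOC)c(O[Si](C(C)C)(C(C)C)C(C)C)c1
F6 | step 6 | racemic tert-butyl(dimethyl){2-methyl-2-[4-(methoxymethoxy)-3-(triisopropylsilyloxy)phenyl]but-3-enyloxy}silane | C=CC(C)(CO[Si](C)(C)C(C)(C)C)c1ccc(OCOC)c(O[Si](C(C)C)(C(C)C)C(C)C)c1
F7 | step 6 | racemic 2-methyl-2-[4-(methoxymethoxy)-3-(triisopropylsilyloxy)phenyl]but-3-en-1-ol | C=CC(C)(CO)c1ccc(OCOC)c(O[Si](C(C)C)(C(C)C)C(C)C)c1
F8 | step 6 | racemic 2-methyl-2-[4-(methoxymethoxy)-3-(triisopropylsilyloxy)phenyl]but-3-enal | C=CC(C)(C=O)c1ccc(OCOC)c(O[Si](C(C)C)(C(C)C)C(C)C)c1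
F9 | step 10 | (3R)-3-methyl-3-[4-(methoxymethoxy)-3-(triisopropylsilyloxy)phenyl]pent-4-en-1-ol | C=C[C@@](C)(CCO)c1ccc(OCOC)c(O[Si](C(C)C)(C(C)C)C(C)C)c1
F10 | step 10 | triisopropyl{5-[(3R)-5-iodo-3-methylpent-1-en-3-yl]-2-(methoxymethoxy)phenoxy}silane | C=C[C@@](C)(CCI)c1ccc(OCOC)c(O[Si](C(C)C)(C(C)C)C(C)C)c1
F11 | step 10 | {(3R)-3-methyl-3-[4-(methoxymethoxy)-3-(triisopropylsilyloxy)phenyl]pent-4-en-1-yl}zinc iodide | C=C[C@@](C)(CC[Zn]I)c1ccc(OCOC)c(O[Si](C(C)C)(C(C)C)C(C)C)c1
F12 | step 18 | {2,3-bis(methoxymethoxy)-5-[(3S,6E)-3,7,11-trimethyldodeca-1,6,10-trien-3-yl]phenyl}boronic acid | C=C[C@](C)(CC/C=C(\C)CCC=C(C)C)c1cc(B(O)O)c(OCOC)c(OCOC)c1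
F13 | step 19 | tris(triethylsilyl) ether of 33 | C=C[C@@](C)(CC/C=C(\C)CCC=C(C)C)c1ccc(O[Si](CC)(CC)CC)c(Oc2cc([C@](C)(C=C)CC/C=C(\C)CCC=C(C)C)cc(O[Si](CC)(CC)CC)c2O[Si](CC)(CC)CC)c1
A1 | alternative 1 | bis(tertiary pinacol boronic ester) with both chains attached | CC1(C)OB(OC1(C)C)[C@@](C)(CC/C=C(\C)CCC=C(C)C)c1ccc(OCOC)c(Oc2cc([C@](C)(B3OC(C)(C)C(C)(C)O3)CC/C=C(\C)CCC=C(C)C)cc(OCOC)c2OCOC)c1
A2 | alternative 1 | heterochiral diaryl ether bis(1-arylethyl N,N-diisopropylcarbamate) | CC(C)N(C(C)C)C(=O)O[C@H](C)c1ccc(OCOC)c(Oc2cc([C@H](C)OC(=O)N(C(C)C)C(C)C)cc(OCOC)c2OCOC)c1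
A3 | alternative 1 | homogeranyl pinacol boronate, 2-[(3E)-4,8-dimethylnona-3,7-dien-1-yl]-4,4,5,5-tetramethyl-1,3,2-dioxaborolane | CC(C)=CCC/C(C)=C/CCB1OC(C)(C)C(C)(C)O1
A4 | alternative 2 | 1-bromo-2,3-bis(methoxymethoxy)-5-[(3S,6E)-3,7,11-trimethyldodeca-1,6,10-trien-3-yl]benzene | C=C[C@](C)(CC/C=C(\C)CCC=C(C)C)c1cc(Br)c(OCOC)c(OCOC)c1
A5 | alternative 2 | 1-bromo-5-[(5E)-6,10-dimethylundeca-1,5,9-trien-2-yl]-2,3-bis(methoxymethoxy)benzene | C=C(CC/C=C(\C)CCC=C(C)C)c1cc(Br)c(OCOC)c(OCOC)c1
A6 | alternative 2 | ethene | C=C
A7 | alternative 3 | tris-MOM ether of the target, identical with 32 | C=C[C@@](C)(CC/C=C(\C)CCC=C(C)C)c1ccc(OCOC)c(Oc2cc([C@](C)(C=C)CC/C=C(\C)CCC=C(C)C)cc(OCOC)c2OCOC)c1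
A8 | alternative 3 | ring A pinacol boronate of the diaryl ether carrying the complete ring B arm | CC1(C)OB(OC1(C)C)c1ccc(OCOC)c(Oc2cc([C@](C)(C=C)CC/C=C(\C)CCC=C(C)C)cc(OCOC)c2OCOC)c1
A9 | alternative 3 | (2E,6E)-farnesyl diethyl phosphate | CCOP(=O)(OCC)OC/C=C(\C)CC/C=C(\C)CCC=C(C)C
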